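The route rests on cutting the bond between the vanillyl ring carbon C1′ and C2 of the dihydropyranone ring. C2 is the β-carbon of the C4 ketone, so the C ring is carried one oxidation level higher, as a chromone (C2=C3–C4=O), and the aryl group is delivered by a rhodium/chiral-diene-catalysed asymmetric 1,4-addition of an arylboronic acid. This one operation joins the complete 8-prenyl-5,7-dioxygenated A/C bicycle to the B ring and sets C2; the C2 aryl group then directs trans C3 hydroxylation. The precursor is 5,7-bis(methoxymethoxy)-8-prenylchromone, built from 5,7-dihydroxychromone by a 5-O-prenyl Claisen–Cope shift.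

Key step: step 7

Remark: the target is read as the (2R,3R)-trans-dihydroflavonol; 5,7-dihydroxychromone and 4-bromo-2-methoxyphenol are taken as commercial (MOM = methoxymethyl, prenyl = 3-methylbut-2-en-1-yl).

Step 1
Reactants: 1 5,7-dihydroxy-4H-chromen-4-one
Product: 2 5-hydroxy-7-(methoxymethoxy)-4H-chromen-4-one
Conditions: MOMCl (1.05 equiv), iPr2NEt, CH2Cl2, 0 °C
Reagents that add atoms: chloromethyl methyl ether (MOMCl), COCCl
Why: Williamson-type O-alkylation (MOM protection): the 5-OH is tied up in a hydrogen bond to the C4 carbonyl, so the free, more acidic 7-OH should react selectively with one equivalent of MOMCl.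

Step 2
Reactants: 2 5-hydroxy-7-(methoxymethoxy)-4H-chromen-4-one
Product: 3 7-(methoxymethoxy)-5-[(3-methylbut-2-en-1-yl)oxy]-4H-chromen-4-one
Conditions: prenyl bromide, K2CO3, DMF, 40–50 °C
Reagents that add atoms: 1-bromo-3-methylbut-2-ene (prenyl bromide), CC(C)=CCBr
Why: Williamson etherification: with the 7-OH blocked, carbonate in DMF should ionise the chelated 5-OH enough for O-alkylation by the reactive allylic bromide, the chromone being inert to these conditions.

Step 3
Reactants: 3 7-(methoxymethoxy)-5-[(3-methylbut-2-en-1-yl)oxy]-4H-chromen-4-one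
Product: 6 5-hydroxy-7-(methoxymethoxy)-8-(3-methylbut-2-en-1-yl)-4H-chromen-4-one, via ortho-Claisen dienone 4 (not isolated), via 8-prenyl dienone 5 (not isolated)
Conditions: Eu(fod)3 (10 mol %), NaHCO3, PhCl, 85 °C
Reagents that add atoms: none
Why: Eu(III)-catalysed domino aromatic Claisen–Cope rearrangement (para-Claisen): the first [3,3] shift can only go to C6 (C4a is blocked), and the Lewis acid chelated between the C4 and C5 oxygens should drive the following [3,3] Cope shift of the 1,1-dimethylallyl group to C8 before tautomerisation, so the prenyl group ends up at C8 with normal connectivity and the 5-OH is regenerated.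

Step 4
Reactants: 6 5-hydroxy-7-(methoxymethoxy)-8-(3-methylbut-2-en-1-yl)-4H-chromen-4-one
Product: 7 5,7-bis(methoxymethoxy)-8-(3-methylbut-2-en-1-yl)-4H-chromen-4-one
Conditions: NaH, MOMCl, DMF, 0 °C → rt
Reagents that add atoms: chloromethyl methyl ether (MOMCl), COCCl
Why: Williamson-type MOM protection: the hydrogen-bonded 5-OH needs full deprotonation with NaH, after which O-alkylation is straightforward and leaves a chromone free of acidic protons for the rhodium step.

Step 5
Reactants: 8 4-bromo-2-methoxyphenol
Product: 9 4-bromo-2-methoxy-1-(methoxymethoxy)benzene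
Conditions: MOMCl, iPr2NEt, CH2Cl2, 0 °C → rt
Reagents that add atoms: chloromethyl methyl ether (MOMCl), COCCl
Why: MOM protection of the phenol (Williamson-type O-alkylation) masks the acidic OH for the lithiation and for the rhodium-catalysed coupling.

Step 6
Reactants: 9 4-bromo-2-methoxy-1-(methoxymethoxy)benzene
Product: 12 [3-methoxy-4-(methoxymethoxy)phenyl]boronic acid, via aryllithium 10 (not isolated), via lithium aryltriisopropoxyborate 11 (not isolated)
Conditions: n-BuLi, THF, −78 °C; B(OiPr)3, −78 °C → rt; dilute aq HCl to pH 5–6, 0 °C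
Reagents that add atoms: triisopropyl borate, CC(C)OB(OC(C)C)OC(C)C; water, O
Why: Bromine–lithium exchange, which at −78 °C outruns MOM-directed ortho-lithiation, followed by borylation with a trialkyl borate and mild hydrolysis of the ate complex, is the standard route to arylboronic acids.

Step 7
Reactants: 7 5,7-bis(methoxymethoxy)-8-(3-methylbut-2-en-1-yl)-4H-chromen-4-one; 12 [3-methoxy-4-(methoxymethoxy)phenyl]boronic acid
Product: 13 (2S)-2-[3-methoxy-4-(methoxymethoxy)phenyl]-5,7-bis(methoxymethoxy)-8-(3-methylbut-2-en-1-yl)-2,3-dihydro-4H-chromen-4-one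
Conditions: 12 (3 equiv), [RhCl(C2H4)2]2 (2.5 mol %), chiral 2,5-diphenylbicyclo[2.2.2]octa-2,5-diene (Ph-bod*, 5.5 mol %, antipode that directs aryl to the Re face of C2), KOH (0.5 equiv), toluene/H2O, 40 °C
Reagents that add atoms: none
Why: Hayashi–Miyaura-type asymmetric conjugate arylation: the aryl group passes from boron to a hydroxo-Rh(I)–diene complex, the chromone C2=C3 bond inserts into the Rh–aryl bond so that the aryl carbon bonds to C2 (the β-carbon of the vinylogous ester), and the oxa-π-allyl rhodium enolate is protonated by water to release the flavanone and the Rh–OH species. The closest known reaction is the Rh/chiral-diene-catalysed 1,4-addition of arylboronic acids to chromones, an established enantioselective entry to flavanones, 5,7-dioxygenated ones included. No ring is closed. The new stereocentre C2 is set by the chiral diene, whose antipode is chosen so that the aryl group is delivered to the Re face of C2 (O1 > C3 > H), giving 2S, the same spatial arrangement as 2R in the target. The step needs 1,4- over 1,2-addition and an untouched prenyl alkene, which the soft aryl–Rh species secures by inserting only the carbonyl-activated C2=C3 bond, and it needs the product not to racemise by retro-oxa-Michael opening, which the substoichiometric base, the biphasic medium and 40 °C are meant to prevent. An excess of 12 covers competing protodeboronation on this electron-rich, slow acceptor.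

Step 8
Reactants: 13 (2S)-2-[3-methoxy-4-(methoxymethoxy)phenyl]-5,7-bis(methoxymethoxy)-8-(3-methylbut-2-en-1-yl)-2,3-dihydro-4H-chromen-4-one
Product: 17 (2R,3R)-3-hydroxy-2-[3-methoxy-4-(methoxymethoxy)phenyl]-5,7-bis(methoxymethoxy)-8-(3-methylbut-2-en-1-yl)-2,3-dihydro-4H-chromen-4-one, via TMS enol ether 14 (not isolated), via silyloxy epoxide 15 (not isolated), via 3-O-TMS ketone 16 (not isolated)
Conditions: Et3N, TMSOTf, CH2Cl2, −78 → −20 °C; pentane, filtration, evaporation (crude used at once); DMDO (1.05 equiv) in acetone/CH2Cl2, −78 °C; then 10 % aq citric acid/THF, 0 °C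
Reagents that add atoms: dimethyldioxirane (DMDO), CC1(C)OO1
Why: Rubottom oxidation: soft enolisation gives the enol silane without a free enolate (no retro-oxa-Michael opening, C2 untouched), DMDO should epoxidise this very electron-rich enol ether at −78 °C much faster than the prenyl alkene and from the face opposite the C2 aryl group, and silyl migration plus hydrolysis then give the 2,3-trans (3R) α-hydroxy ketone under substrate control.

Step 9
Reactants: 17 (2R,3R)-3-hydroxy-2-[3-methoxy-4-(methoxymethoxy)phenyl]-5,7-bis(methoxymethoxy)-8-(3-methylbut-2-en-1-yl)-2,3-dihydro-4H-chromen-4-one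
Product: 18 (2R,3R)-3,5,7-trihydroxy-2-(4-hydroxy-3-methoxyphenyl)-8-(3-methylbut-2-en-1-yl)-2,3-dihydro-4H-chromen-4-one
Conditions: HCl (1.25 M in MeOH), 0 °C → rt, monitored
Reagents that add atoms: none
Why: Acid-catalysed acetal methanolysis removes all three MOM groups in one operation, mild methanolic HCl at or below room temperature being the conditions under which ortho-prenyl phenols and the dihydroflavonol stereocentres are expected to survive.

Compound list
1 | 5,7-dihydroxy-4H-chromen-4-one | O=c1ccoc2cc(O)cc(O)c12 | starting material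
2 | 5-hydroxy-7-(methoxymethoxy)-4H-chromen-4-one | O=c1ccoc2cc(OCOC)cc(O)c12 | intermediate
3 | 7-(methoxymethoxy)-5-[(3-methylbut-2-en-1-yl)oxy]-4H-chromen-4-one | O=c1ccoc2cc(OCOC)cc(OCC=C(C)C)c12 | intermediate
4 | 7-(methoxymethoxy)-6-(2-methylbut-3-en-2-yl)-6H-chromene-4,5-dione (ortho-Claisen dienone, racemic at C6) | O=C1C=COC2=C1C(=O)C(C(C)(C)C=C)C(OCOC)=C2 | intermediate
5 | 7-(methoxymethoxy)-8-(3-methylbut-2-en-1-yl)-8H-chromene-4,5-dione (Cope dienone, racemic at C8) | O=C1C=COC2=C1C(=O)C=C(OCOC)C2CC=C(C)C | intermediate
6 | 5-hydroxy-7-(methoxymethoxy)-8-(3-methylbut-2-en-1-yl)-4H-chromen-4-one | O=c1ccoc2c(CC=C(C)C)c(OCOC)cc(O)c12 | intermediate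
7 | 5,7-bis(methoxymethoxy)-8-(3-methylbut-2-en-1-yl)-4H-chromen-4-one | O=c1ccoc2c(CC=C(C)C)c(OCOC)cc(OCOC)c12 | intermediate
8 | 4-bromo-2-methoxyphenol | COc1cc(Br)ccc1O | starting material
9 | 4-bromo-2-methoxy-1-(methoxymethoxy)benzene | COCOc1ccc(Br)cc1OC | intermediate
10 | [3-methoxy-4-(methoxymethoxy)phenyl]lithium | [Li]c1ccc(OCOC)c(OC)c1 | intermediate
11 | lithium [3-methoxy-4-(methoxymethoxy)phenyl]tri(propan-2-yloxy)borate | [Li+].CC(C)O[B-](OC(C)C)(OC(C)C)c1ccc(OCOC)c(OC)c1 | intermediate
12 | [3-methoxy-4-(methoxymethoxy)phenyl]boronic acid | COCOc1ccc(B(O)O)cc1OC | intermediate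
13 | (2S)-2-[3-methoxy-4-(methoxymethoxy)phenyl]-5,7-bis(methoxymethoxy)-8-(3-methylbut-2-en-1-yl)-2,3-dihydro-4H-chromen-4-one | COc1cc([C@H]2Oc3c(CC=C(C)C)c(OCOC)cc(OCOC)c3C(=O)C2)ccc1OCOC | intermediate
14 | {[(2S)-2-[3-methoxy-4-(methoxymethoxy)phenyl]-5,7-bis(methoxymethoxy)-8-(3-methylbut-2-en-1-yl)-2H-chromen-4-yl]oxy}trimethylsilane | COc1cc([C@H]2Oc3c(CC=C(C)C)c(OCOC)cc(OCOC)c3C(O[Si](C)(C)C)=C2)ccc1OCOC | intermediate
15 | 3,4-epoxide of 14 (4-trimethylsilyloxy-3,4-epoxychromane, epoxide oxygen on the face opposite the C2 aryl group) | COc1cc([C@H]2Oc3c(CC=C(C)C)c(OCOC)cc(OCOC)c3[C@]4(O[Si](C)(C)C)O[C@@H]42)ccc1OCOC | intermediate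
16 | (2R,3R)-2-[3-methoxy-4-(methoxymethoxy)phenyl]-5,7-bis(methoxymethoxy)-8-(3-methylbut-2-en-1-yl)-3-(trimethylsilyloxy)-2,3-dihydro-4H-chromen-4-one | COc1cc([C@H]2Oc3c(CC=C(C)C)c(OCOC)cc(OCOC)c3C(=O)[C@@H]2O[Si](C)(C)C)ccc1OCOC | intermediate
17 | (2R,3R)-3-hydroxy-2-[3-methoxy-4-(methoxymethoxy)phenyl]-5,7-bis(methoxymethoxy)-8-(3-methylbut-2-en-1-yl)-2,3-dihydro-4H-chromen-4-one | COc1cc([C@H]2Oc3c(CC=C(C)C)c(OCOC)cc(OCOC)c3C(=O)[C@@H]2O)ccc1OCOC | intermediate
18 | (2R,3R)-3,5,7-trihydroxy-2-(4-hydroxy-3-methoxyphenyl)-8-(3-methylbut-2-en-1-yl)-2,3-dihydro-4H-chromen-4-one | COc1cc([C@H]2Oc3c(CC=C(C)C)c(O)cc(O)c3C(=O)[C@@H]2O)ccc1O | target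

Total step count: 9
Longest linear sequence: 7 steps (steps 1, 2, 3, 4, 7, 8, 9); the boronic acid branch has 2 steps (5, 6).

Steps most likely to fail

1. Step 8. What may go wrong: the dioxirane may also epoxidise the prenyl alkene, the silyl triflate may attack the aryl MOM acetals, or facial selectivity at C3 may be incomplete. The fallback replaces the enol-silane epoxidation by a direct enolate oxidation that is inert to isolated alkenes. It sets out from 13: deprotonation with KHMDS in THF at −78 °C gives the potassium enolate F1, which is hydroxylated in the same flask by 3-phenyl-2-(phenylsulfonyl)oxaziridine from the face opposite the C2 aryl group. After an ammonium chloride quench at low temperature it comes back to the route at 17. The enolate is kept cold and short-lived to suppress ring opening to the chalcone.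

2. Step 7. What may go wrong: insertion into the electron-rich chromone may be slower than protodeboronation of the electron-rich boronic acid, and aqueous base may erode the enantiomeric purity by ring opening and re-closure. The fallback changes the aryl donor and works without water or base. It sets out from 9 and 7: bromine–lithium exchange to 10 and transmetalation with ZnCl2 give [3-methoxy-4-(methoxymethoxy)phenyl]zinc chloride F2. This is added to 7 in THF at room temperature under Rh(I)/BINAP catalysis (ligand antipode chosen for 2S) in the presence of Me3SiCl, which activates the chromone and silylates the enolate as it forms. The sequence comes back to the route at enol silane 14, which is oxidised as in the second stage of step 8.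

3. Step 9. What may go wrong: under Brønsted acid the freed 7-OH may add to the protonated prenyl alkene (chroman formation), the alkene may take up HCl or methanol, or C2/C3 may epimerise on prolonged exposure. The fallback replaces acid solvolysis by a buffered silyl-transfer cleavage. It sets out from 17: TMSOTf/2,2′-bipyridyl in CH2Cl2 at 0 °C exchanges the three aryl methoxymethyl acetals for silyl ethers and silylates the 3-OH, giving (2R,3R)-2-[3-methoxy-4-(trimethylsilyloxy)phenyl]-8-(3-methylbut-2-en-1-yl)-3,5,7-tris(trimethylsilyloxy)-2,3-dihydro-4H-chromen-4-one F3. Addition of water then hydrolyses the silyl ethers under near-neutral conditions and the sequence comes back to the route at 18.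

Further compounds
F1 | step 8 | potassium enolate of 13 (potassium (2S)-2-[3-methoxy-4-(methoxymethoxy)phenyl]-5,7-bis(methoxymethoxy)-8-(3-methylbut-2-en-1-yl)-2H-chromen-4-olate) | COc1cc([C@H]2Oc3c(CC=C(C)C)c(OCOC)cc(OCOC)c3C([O-])=C2)ccc1OCOC.[K+]
F2 | step 7 | [3-methoxy-4-(methoxymethoxy)phenyl]zinc chloride | Cl[Zn]c1ccc(OCOC)c(OC)c1
F3 | step 9 | (2R,3R)-2-[3-methoxy-4-(trimethylsilyloxy)phenyl]-8-(3-methylbut-2-en-1-yl)-3,5,7-tris(trimethylsilyloxy)-2,3-dihydro-4H-chromen-4-one | COc1cc([C@H]2Oc3c(CC=C(C)C)c(O[Si](C)(C)C)cc(O[Si](C)(C)C)c3C(=O)[C@@H]2O[Si](C)(C)C)ccc1O[Si](C)(C)C
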